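(All runs stem from a simulated flask on assumed constants, and the scatter is random.)

Take the ratio of two reagent doses, north over noon, before you follow your hunch that the longer time in north carries bis adduct far past noon's.

| flask | substrate | reagent | remark | time |
|---|---|---|---|---|
| summer | 1 mM | 0.55 mM | run made earlier |  |
| noon | 1 mM | 6.3 mM | run made earlier |  |
| north | 1.0 mM | 4.00 mM |  | 10 min |
| west | 1.0 mM | 2.00 mM |  | 10 min |
| south-east | 1.0 mM | 0.500 mM |  | 10 min |

| run | time / min | bis adduct / % | substrate / % |
|---|---|---|---|
| summer | 1.00 | 0.5 | 79.1 |
| summer | 2.00 | 0 | 67.7 |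
| summer | 3.00 | 0 | 61.7 |
| summer | 4.00 | 0.1 | 56.5 |
| summer | 5.00 | 1.3 | 53.8 |
| noon | 0.417 | 2.8 | 26.0 |
| noon | 1.33 | 8.3 | 1.4 |
| noon | 2.50 | 16.7 | 0 |
| noon | 4.00 | 20.4 | 0 |
| noon | 5.00 | 22.1 | 1.4 |

(standard deviation of a reading: 0.5 percentage points)

- a reading or a percentage of bis adduct counts all its forms, free or not

- which of these holds the largest part of the substrate at the end of north (substrate / tris adduct / mono adduct / bis adduct)
- which of these holds the largest part of the substrate at the end of west (substrate / tris adduct / mono adduct / bis adduct)
- which of these holds the largest part of the substrate at the end of south-east (substrate / tris adduct / mono adduct / bis adduct)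
- final bis adduct in north, as a percentage of the substrate charged

Multiply c(reagent), less one equivalent taken by the substrate charge, by the time. This gives 1.80 M·s for north and 1.59 M·s for noon at its last reading. Call this product the reagent dose. Assume each addition is first order in reagent, so pseudo-first-order on the dose; at one substrate charge, equal dose then means equal contents.

The ratio is 1.13, so place north just beyond noon's last reading. Noon's bis adduct readings rose 1.7 percentage points over the last interval, each reading carrying a scatter of 0.5 points, and extending that rise per unit of dose gives my number for north, 23.2 %. Expect mono adduct to lead in north, less firmly, and in west, whose dose is smaller. Expect substrate to lead in south-east, where reagent is the limiting reagent.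

The forecast gives mono adduct, mono adduct and substrate in those flasks and 22 % of bis adduct in north: “Mono dominates”.

The flask gives mono adduct at 47.1 % in north, with bis adduct at 22.8 %; mono adduct at 77.8 % in west; and substrate at 52.6 % in south-east.

    substrate + reagent → mono adduct (k = 9.00 L mol⁻¹ s⁻¹)
    reagent + mono adduct → bis adduct (k = 0.520 L mol⁻¹ s⁻¹)
    reagent + bis adduct → tris adduct (k = 4.30 L mol⁻¹ s⁻¹)
    crystals ⇌ bis adduct, rate k4*(cs4 - [bis adduct]) while solid is left; crystals form when [bis adduct] > cs4 (solubility = 0.0490 mM, k = 4.00 s⁻¹)
    bis adduct → over-reaction product (k = 7.50 × 10⁻⁶ s⁻¹)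

Now dose the flask that differs from north by holding 0.60 mM of substrate: it gets 2.04 M·s. Let mono adduct fall exponentially with dose, and raise north's mono adduct share to the dose ratio. That gives 42.6 %, and the flask holds 40.7 %. In that neighbouring flask tris adduct holds the most, at 53.6 %, and bis adduct stands at 5.65 %.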